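The readings come from a simulation with made-up constants, noise included.

We begin with the easy step, the start of a portion, and then fold the recipes below into one number.

| flask | solid substrate | partner | remark | time |
|---|---|---|---|---|
| ochre | 0.050 M | 0.073 M (in portions, 4) | run made earlier; portions every 3.0 h |  |
| violet | 0.050 M | 0.24 M (in portions, 4) | run made earlier; portions every 3.0 h |  |
| red | 0.13 M | 0.060 M (in portions, 4) | run made earlier; portions every 3.0 h |  |
| Sunday's | 0.20 M | 0.0600 M (in portions, 4) | the portions of partner follow each other after 0.80 h, the first at the start | 12 h |
| Monday's | 0.080 M | 0.200 M (in portions, 4) | the portions of partner follow each other after 1.0 h, the first at the start | 12 h |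
| Friday's | 0.20 M | 0.120 M (in portions, 4) | the portions of partner follow each other after 2.0 h, the first at the start | 12 h |
| Thursday's | 0.050 M | 0.0600 M (in portions, 4) | the portions of partner follow each other after 3.0 h, the first at the start | 12 h |

| run | time / h | target / % | solid substrate / % |
|---|---|---|---|
| ochre | 1.50 | 5.8 | 55.7 |
| ochre | 3.00 | 9.0 | 50.8 |
| ochre | 5.00 | 18.5 | 36.1 |
| ochre | 6.00 | 21.0 | 30.8 |
| violet | 0.500 | 6.2 | 56.3 |
| violet | 1.00 | 13.0 | 49.5 |
| violet | 2.50 | 24.2 | 30.1 |
| violet | 6.00 | 59.0 | 0 |
| red | 0.500 | 0 | 84.6 |
| red | 1.00 | 1.3 | 83.7 |
| red | 2.50 | 2.1 | 83.5 |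
| red | 6.00 | 7.0 | 75.7 |

(readings scatter by 0.5 percentage points)

- at the start none of the solid substrate is in solution
- what has only dissolved of solid substrate counts as not reacted
- a reading or a percentage of target counts all its forms, free or not

- ranking by amount of target, in percent of the solid substrate charged, from high to low, at 12 h (Sunday's / Monday's / Friday's / Thursday's)
- the amount of target, in percent of the solid substrate charged of the flask you put first, at 12 h
- the amount of target, in percent of the solid substrate charged of the flask you put last, at 12 h

In the ochre run the first portion of partner has given 5.8% of target by 1.50 h. If c(partner) decays exponentially into target, that reading gives a pseudo-first-order constant k of 0.115 h⁻¹. The violet run, with 0.24 M of partner against 0.073 M, reads 0.115 h⁻¹, about the same, so we take the rate of target as k·c(partner).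

A portion that has stood for a span s has then turned over the fraction one minus exp(−ks). Summing the portions as a geometric series gives the reach N, the partner turned over by the asked time as a fraction of the solid substrate charged: 0.213 for Sunday's. Friday's has 0.380, Thursday's 0.656 and Monday's 1.75. Monday's reach stands above one, so we cap it there, and we rank Monday's, Thursday's, Friday's, Sunday's.

Is one number enough? With two portions behind them at 6.00 h, the ochre run has N of 0.289 and the red run 0.0914, yet the target readings are 0.726 and 0.766 of these. It is not, then: a second factor is needed. Using their mean, 0.746, we expect 74.6% for Monday's and 15.9% for Sunday's.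

The forecast gives Monday's > Thursday's > Friday's > Sunday's, with 68% (58% to 74%) and 9.5% (7.5% to 11.5%): “Target rate tracks partner, about 0.13 h⁻¹ × [partner], and ignores substrate charge while solid remains.” The order is ours, but our Sunday's figure is higher than its range.

The flasks give Monday's > Thursday's > Friday's > Sunday's, with 70.4% for Monday's and 12.1% for Sunday's.

    target ⇌ isomer of the product (K = 1.36, k = 6.55 × 10⁻⁵ s⁻¹)
    dissolved substrate + partner → target (k = 0.00194 M⁻¹ s⁻¹)
    solid substrate ⇌ dissolved substrate, rate k3*(cs3 - [dissolved substrate]) while solid is left; crystals form when [dissolved substrate] > cs3 (solubility = 19.0 mM, k = 0.00397 s⁻¹)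
    solid product ⇌ target, rate k4*(cs4 - [target]) while solid is left; crystals form when [target] > cs4 (solubility = 20.0 mM, k = 7.01 × 10⁻⁴ s⁻¹)

Sunday's conversion of 22.6% stands beside its N of 0.213, and the flask splits it into target, 12.1%, and isomer of the product, 10.6%. In Monday's flask the conversion of dissolved substrate with partner had 94% of its turnover up to 12 h behind it at 6.00 h, when solid substrate stood at 0% and target at 72.3%. After that, isomer of the product rose to 29.5% by 12.0 h while target eased to 70.4%. The neighbour of Monday's with 0.14 M of solid substrate has N of 1.00, and there target stands at 78.1% and isomer of the product at 18.7%, with 3.1% of the charge still there, solid or dissolved.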